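**Retrosynthetic overview**
- The aldehyde oxygen goes in last: the target comes from its 2-isopropenyl analogue by SeO2 allylic oxidation of the CH3 group.
- The Ar–CH(CH3)OAc bond comes from the ring-complete aryl bromide and racemic 1-bromoethyl acetate by enantioselective nickel radical cross-coupling, with the catalyst setting the benzylic centre on a single ring enantiomer.
- The C3 isovalerate and the absolute 2R,3S ring configuration come from the racemic trans-3-ol by benzotetramisole-catalysed acylative kinetic resolution with isovaleric acid.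
- Key disconnection C2–C3: the dihydrofuran ring (the only ring formed, on the existing benzene ring) is closed by light-driven δ-hydrogen transfer and 1,5-biradical recombination in an O-methallyl salicylaldehyde.
- The arene comes from 4-bromophenol, formaldehyde (ortho-formylation) and methallyl chloride (O-alkylation).

Assumption: the SMILES is read as the 2,3-trans (2R,3S) dihydrobenzofuran with an S 1-acetoxyethyl group at C5; (R)-BTM in step 4 and the (S,S) ligand in step 5 are taken to give the senses shown, and their mirror-image forms are equally available if a pilot run shows otherwise.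

**Step 1**
Reactants: 1 4-bromophenol; 2 paraformaldehyde (formaldehyde source)
Product: 3 5-bromo-2-hydroxybenzaldehyde
Conditions: MgCl2, Et3N, MeCN, reflux; then 1 M HCl
Reagents that add atoms: none
Why: Magnesium-phenoxide-directed ortho-formylation (Hansen–Skattebøl reaction), in which the chelated phenoxide is hydroxymethylated only at the free ortho position (para is blocked by bromine) and a second formaldehyde takes up hydride to give the aldehyde.

**Step 2**
Reactants: 3 5-bromo-2-hydroxybenzaldehyde; 4 3-chloro-2-methylprop-1-ene (methallyl chloride)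
Product: 5 5-bromo-2-[(2-methylprop-2-en-1-yl)oxy]benzaldehyde
Conditions: K2CO3, NaI (cat.), DMF, 60 °C
Reagents that add atoms: none
Why: Williamson ether synthesis, an SN2 reaction of the acidic salicylaldehyde phenoxide with a reactive allylic chloride, which tolerates the aldehyde and the aryl bromide.

**Step 3**
Reactants: 5 5-bromo-2-[(2-methylprop-2-en-1-yl)oxy]benzaldehyde
Product: 7 racemic trans-5-bromo-2-(prop-1-en-2-yl)-2,3-dihydro-1-benzofuran-3-ol (2R,3S enantiomer drawn), via 1,5-biradical 6 (not isolated)
Conditions: hν (365 nm), degassed MeCN (0.01 M), rt; chromatography on Et3N-washed silica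
Reagents that add atoms: none
Why: Norrish–Yang-type photocyclisation of an ortho-alkoxy aryl aldehyde, in which the excited carbonyl oxygen abstracts the allylic, oxygen-activated OCH2 hydrogen through a seven-membered transition state and the 1,5-biradical 6 recombines at C2–C3 to close the five-membered ring with the isopropenyl group anti to the solvent-bonded OH (trans, racemic because nothing in 5 is chiral), the aryl bromide being kept because its C–Br bond (about 80 kcal/mol) lies above the triplet energy and survives 365 nm light.

**Step 4**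
Reactants: 7 racemic trans-5-bromo-2-(prop-1-en-2-yl)-2,3-dihydro-1-benzofuran-3-ol; 8 3-methylbutanoic acid (isovaleric acid)
Product: 10 (2R,3S)-5-bromo-2-(prop-1-en-2-yl)-2,3-dihydro-1-benzofuran-3-yl 3-methylbutanoate, via mixed anhydride 9 (not isolated)
Conditions: (R)-BTM (5 mol %), Piv2O (0.55 equiv), i-Pr2NEt (1.2 equiv), 8 (0.5 equiv), CH2Cl2, rt, to about 45% conversion
Reagents that add atoms: none
Why: Acylative kinetic resolution by benzotetramisole acyl transfer (mixed-anhydride method), in which the acid and pivalic anhydride form 9, the catalyst takes up only the unhindered isovaleryl group and passes it to the 3S alcohol (the benzylic carbinol with the spatial arrangement of an (R)-1-arylethanol), so the 2R,3S enantiomer of 7 is esterified with retention at C3 while its 2S,3R enantiomer stays as the alcohol and is separated on silica.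

**Step 5**
Reactants: 10 (2R,3S)-5-bromo-2-(prop-1-en-2-yl)-2,3-dihydro-1-benzofuran-3-yl 3-methylbutanoate; 11 1-bromoethyl acetate (racemic)
Product: 12 (2R,3S)-5-[(1S)-1-acetoxyethyl]-2-(prop-1-en-2-yl)-2,3-dihydro-1-benzofuran-3-yl 3-methylbutanoate
Conditions: NiBr2·diglyme (10 mol %), (S,S)-4-heptyl-BiOX (20 mol %), Mn powder (3 equiv), NaI (1 equiv), 11 (2 equiv, slow addition), 1,4-dioxane/DMA 4:1, rt
Reagents that add atoms: none
Why: Proposed new method: zerovalent nickel inserts into the C–Br bond of 10, halogen abstraction from 11 by a low-valent nickel species gives the nucleophilic 1-acetoxyethyl radical, and capture of this radical by the chiral aryl-nickel complex followed by reductive elimination sets the S benzylic centre from the racemic bromide under ligand control, the ring stereocentres being too remote to interfere; the closest known reaction types are the nickel/BiOX enantioselective reductive cross-coupling of aryl halides with secondary benzylic chlorides and the nickel-catalysed enantioconvergent coupling of racemic 1-haloalkyl esters.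

**Step 6**
Reactants: 12 (2R,3S)-5-[(1S)-1-acetoxyethyl]-2-(prop-1-en-2-yl)-2,3-dihydro-1-benzofuran-3-yl 3-methylbutanoate
Product: 13 (1S)-1-[(2R,3S)-3-[(3-methylbutanoyl)oxy]-2-(3-oxoprop-1-en-2-yl)-2,3-dihydro-1-benzofuran-5-yl]ethyl acetate
Conditions: SeO2 (1.5 equiv), 1,4-dioxane, 70 °C
Reagents that add atoms: selenium dioxide, O=[Se]=O
Why: Riley allylic oxidation, in which the ene reaction of SeO2 at the terminal CH2 takes hydrogen from the methyl group, a [2,3]-shift and further oxidation give the 2-substituted acrolein, the hindered C2–H flanked by two oxygen-bearing carbons is left alone (the selectivity known for 2-isopropenyl-dihydrobenzofurans), and no stereocentre is touched.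

**Compound list**
1 | 4-bromophenol | Oc1ccc(Br)cc1 | starting material
2 | paraformaldehyde (as formaldehyde) | C=O | starting material
3 | 5-bromo-2-hydroxybenzaldehyde | O=Cc1cc(Br)ccc1O | intermediate
4 | 3-chloro-2-methylprop-1-ene | C=C(C)CCl | starting material
5 | 5-bromo-2-[(2-methylprop-2-en-1-yl)oxy]benzaldehyde | C=C(C)COc1ccc(Br)cc1C=O | intermediate
6 | 1,5-biradical (hydroxybenzyl radical and 1-aryloxy-2-methylallyl radical) from 5 | C=C(C)[CH]Oc1ccc(Br)cc1[CH]O | intermediate
7 | racemic trans-5-bromo-2-(prop-1-en-2-yl)-2,3-dihydro-1-benzofuran-3-ol (2R,3S enantiomer drawn) | C=C(C)[C@H]1Oc2ccc(Br)cc2[C@@H]1O | intermediate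
8 | 3-methylbutanoic acid | CC(C)CC(=O)O | starting material
9 | 3-methylbutanoic pivalic anhydride | CC(C)CC(=O)OC(=O)C(C)(C)C | intermediate
10 | (2R,3S)-5-bromo-2-(prop-1-en-2-yl)-2,3-dihydro-1-benzofuran-3-yl 3-methylbutanoate | C=C(C)[C@H]1Oc2ccc(Br)cc2[C@@H]1OC(=O)CC(C)C | intermediate
11 | 1-bromoethyl acetate (racemic) | CC(Br)OC(C)=O | starting material
12 | (2R,3S)-5-[(1S)-1-acetoxyethyl]-2-(prop-1-en-2-yl)-2,3-dihydro-1-benzofuran-3-yl 3-methylbutanoate | C=C(C)[C@H]1Oc2ccc([C@H](C)OC(C)=O)cc2[C@@H]1OC(=O)CC(C)C | intermediate
13 | (1S)-1-[(2R,3S)-3-[(3-methylbutanoyl)oxy]-2-(3-oxoprop-1-en-2-yl)-2,3-dihydro-1-benzofuran-5-yl]ethyl acetate | C=C(C=O)[C@H]1Oc2ccc([C@H](C)OC(C)=O)cc2[C@@H]1OC(=O)CC(C)C | target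

**Totals**
Total step count: 6. Longest linear sequence: 6 steps (1 → 3 → 5 → 7 → 10 → 12 → 13). Step 4 is a resolution, so its yield is capped at half of racemic 7.

**Three steps most likely to fail, with fallbacks**

Step 3 (photocyclisation). The risks are oxetane formation with the pendant alkene, closure at the far allyl terminus to a seven-membered ring, a poor trans:cis ratio, and some C–Br homolysis from the excited state. The fallback closes the ring by ionic sulfur-ylide annulation. It sets out from 3 and comes back at 7. Compound 4 and dimethyl sulfide give dimethyl(2-methylprop-2-en-1-yl)sulfonium chloride F1. F1 and 3 with Cs2CO3 in MeCN undergo ylide addition to the aldehyde and then 5-exo-tet displacement of Me2S by the neighbouring phenoxide, giving racemic trans alcohol 7 after removal of any cis isomer.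

Step 5 (asymmetric nickel radical coupling). The risks are low enantioselectivity, slow insertion of zerovalent nickel into the electron-rich aryl bromide, and ionisation of the cyclic allyl aryl ether or the benzylic ester by zerovalent nickel. The fallback builds the side chain by two-electron chemistry before the ring is made. It sets out from 5 and comes back at 12.
- Internal Heck arylation of butyl vinyl ether with 5 (Pd(OAc)2, dppp, K2CO3, DMF/H2O, 80 °C) gives 5-(1-butoxyethenyl)-2-[(2-methylprop-2-en-1-yl)oxy]benzaldehyde F2.
- Dilute HCl work-up hydrolyses it to 5-acetyl-2-[(2-methylprop-2-en-1-yl)oxy]benzaldehyde F3.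
- Irradiation as in step 3 gives, through the 1,5-biradical F4, racemic trans-1-[3-hydroxy-2-(prop-1-en-2-yl)-2,3-dihydro-1-benzofuran-5-yl]ethan-1-one F5, since only the ortho-alkoxy aldehyde has a hydrogen within reach.
- Resolution as in step 4 (8, Piv2O, (R)-BTM, through 9) gives (2R,3S)-5-acetyl-2-(prop-1-en-2-yl)-2,3-dihydro-1-benzofuran-3-yl 3-methylbutanoate F6.
- Noyori transfer hydrogenation (RuCl[(S,S)-TsDPEN](p-cymene), HCO2H/Et3N, rt) gives (2R,3S)-5-[(1S)-1-hydroxyethyl]-2-(prop-1-en-2-yl)-2,3-dihydro-1-benzofuran-3-yl 3-methylbutanoate F7.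
- Ac2O, pyridine and DMAP (cat.) at 0 °C give 12.

Step 6 (direct SeO2 oxidation to the enal). The risks are that warm, weakly acidic selenous acid ionises the C3 ester (loss of isovaleric acid to a benzofuran) or the benzylic acetate, and that the reaction stalls at the alcohol. The fallback stages the oxidation under neutral conditions at room temperature. It sets out from 12 and comes back at 13. SeO2 (cat.) with t-BuOOH in CH2Cl2 at rt stops at (2R,3S)-5-[(1S)-1-acetoxyethyl]-2-(3-hydroxyprop-1-en-2-yl)-2,3-dihydro-1-benzofuran-3-yl 3-methylbutanoate F8. Activated MnO2 in CH2Cl2 at rt then oxidises only the primary allylic alcohol to give 13.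

**Further compounds**
F1 | step 3 | dimethyl(2-methylprop-2-en-1-yl)sulfonium chloride | C=C(C)C[S+](C)C.[Cl-]
F2 | step 5 | 5-(1-butoxyethenyl)-2-[(2-methylprop-2-en-1-yl)oxy]benzaldehyde | C=C(C)COc1ccc(C(=C)OCCCC)cc1C=O
F3 | step 5 | 5-acetyl-2-[(2-methylprop-2-en-1-yl)oxy]benzaldehyde | C=C(C)COc1ccc(C(C)=O)cc1C=O
F4 | step 5 | 1,5-biradical (hydroxybenzyl radical and 1-aryloxy-2-methylallyl radical) from F3 | C=C(C)[CH]Oc1ccc(C(C)=O)cc1[CH]O
F5 | step 5 | racemic trans-1-[3-hydroxy-2-(prop-1-en-2-yl)-2,3-dihydro-1-benzofuran-5-yl]ethan-1-one (2R,3S enantiomer drawn) | C=C(C)[C@H]1Oc2ccc(C(C)=O)cc2[C@@H]1O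
F6 | step 5 | (2R,3S)-5-acetyl-2-(prop-1-en-2-yl)-2,3-dihydro-1-benzofuran-3-yl 3-methylbutanoate | C=C(C)[C@H]1Oc2ccc(C(C)=O)cc2[C@@H]1OC(=O)CC(C)C
F7 | step 5 | (2R,3S)-5-[(1S)-1-hydroxyethyl]-2-(prop-1-en-2-yl)-2,3-dihydro-1-benzofuran-3-yl 3-methylbutanoate | C=C(C)[C@H]1Oc2ccc([C@H](C)O)cc2[C@@H]1OC(=O)CC(C)C
F8 | step 6 | (2R,3S)-5-[(1S)-1-acetoxyethyl]-2-(3-hydroxyprop-1-en-2-yl)-2,3-dihydro-1-benzofuran-3-yl 3-methylbutanoate | C=C(CO)[C@H]1Oc2ccc([C@H](C)OC(C)=O)cc2[C@@H]1OC(=O)CC(C)C
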